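**Plan**
- Retrosynthesis: the ten benzyl ethers and a blocking bromine are cut first, then the interflavan C4–C6 bond, then, in ring C of the upper unit, O1–C8a and C3–C4 together.
- Enabling feature: in ring C, C3 lies between the O-bearing C2 and the benzylic C4, and C8a of ring A is ortho to C4a. At the ketone level C3 is a 1,3-dithiane acyl-anion carbon next to the C2 alkoxide (a 1,3-C,O-dinucleophile), and C4–C4a–C8a is a 2-fluorobenzyl chloride (a 1,3-dielectrophile).
- Forward: ring A piece (steps 1–3), dithianyl carbinol (step 4), formal [3+3] annulation that builds ring C on ring A (step 5), dithiane to ketone, reduction, C4 oxidation, union with the lower unit at C6, global hydrogenolysis.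
- Stereochemistry: the lower unit is bought as (−)-epicatechin. Upper C2 and C3 are set together by catalytic transfer hydrogenation of the racemic, enolisable flavan-3-one under dynamic kinetic resolution. Upper C4 is relayed from C3 (attack anti to the 3-OH) in the coupling.
- Helpers: the dithiane (umpolung of C3, removed in step 6), fluoride (lost in step 5), the C8 bromine (forces coupling at C6, removed with the benzyl groups).

Key step: step 5

Assumption: compounds 1, 5, 6, 15 and 18 are taken as commercial; which enantiomer of the TsDPEN ligand delivers the (2R,3R) alcohol in step 7 is fixed on the first run.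

**Step 1**
Reactants: 1 2,4,6-trifluorobenzaldehyde
Product: 2 2,4-bis(benzyloxy)-6-fluorobenzaldehyde
Conditions: BnOH (2.1 equiv), NaH, DMF, −20 °C to rt
Reagents that add atoms: benzyl alcohol OCc1ccccc1
Why: Double SNAr, in which the formyl group activates the para and then one ortho fluorine toward benzyloxide, and the ring bearing two alkoxy groups should be too electron-rich to lose the third fluorine under these conditions.

**Step 2**
Reactants: 2 2,4-bis(benzyloxy)-6-fluorobenzaldehyde
Product: 3 [2,4-bis(benzyloxy)-6-fluorophenyl]methanol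
Conditions: NaBH4, THF/MeOH, 0 °C
Reagents that add atoms: none
Why: Borohydride reduction of an aryl aldehyde, to which the aryl fluoride and the benzyl ethers are inert.

**Step 3**
Reactants: 3 [2,4-bis(benzyloxy)-6-fluorophenyl]methanol
Product: 4 1,5-bis(benzyloxy)-2-(chloromethyl)-3-fluorobenzene
Conditions: SOCl2, 2,6-lutidine, CH2Cl2, 0 °C; used without chromatography
Reagents that add atoms: thionyl chloride O=S(Cl)Cl
Why: Chlorodehydroxylation of an electron-rich benzylic alcohol through its chlorosulfite, buffered by the hindered base so that the acid-sensitive benzylic chloride survives until it is used.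

**Step 4**
Reactants: 5 1,3-dithiane; 6 4-(benzyloxy)benzaldehyde
Product: 8 rac-[4-(benzyloxy)phenyl](1,3-dithian-2-yl)methanol, via 2-lithio-1,3-dithiane 7 (not isolated)
Conditions: n-BuLi, THF, −30 °C; then 6, −78 °C; H2O
Reagents that add atoms: none
Why: Corey–Seebach addition of a lithiated dithiane to an aryl aldehyde; the carbinol centre (future C2) is made racemic on purpose because it is set later under dynamic kinetic resolution.

**Step 5**
Reactants: 8 rac-[4-(benzyloxy)phenyl](1,3-dithian-2-yl)methanol; 4 1,5-bis(benzyloxy)-2-(chloromethyl)-3-fluorobenzene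
Product: 11 rac-5,7-bis(benzyloxy)-2-[4-(benzyloxy)phenyl]spiro[chromane-3,2'-[1,3]dithiane], via dilithio dianion 9 (not isolated), via open-chain lithium alkoxide 10 (not isolated)
Conditions: n-BuLi (2.1 equiv), THF, −78 to −20 °C; 4, −78 to 0 °C; then KOt-Bu, DMPU, 65 °C
Reagents that add atoms: none
Why: Proposed new method: double deprotonation of 8 gives a vicinal O,C-dianion in which the oxide cannot leave as a beta-leaving group; its soft dithianyl carbanion (C3, the future carbinol carbon in acyl-anion form) is alkylated by the benzylic chloride of 4 (C3–C4), and after Li/K exchange the C2 alkoxide displaces the ortho fluoride through a Meisenheimer intermediate (O1–C8a). The closest known reaction types are the Corey–Seebach alkylation of 2-lithio-1,3-dithianes with benzyl halides and the base-mediated intramolecular SNAr of 3-(2-fluoroaryl)propan-1-olates to chromans, merged here into one formal [3+3] annulation. Ring C closes by a 6-exo-trig addition–elimination at C8a, favoured by the fully substituted C3 (Thorpe–Ingold effect). No stereocentre of the target is fixed here: C2 is carried racemic and C3 is a non-stereogenic spiro dithioketal, both being set in step 7. The step needs C- over O-alkylation and six- over five-membered O-arylation: the far more nucleophilic carbanion secures the first, and the second is built in because C3 carries sulfur and no oxygen, so O1 is the only alkoxide within reach of C8a, and fluoride is the only leaving group on ring A.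

**Step 6**
Reactants: 11 rac-5,7-bis(benzyloxy)-2-[4-(benzyloxy)phenyl]spiro[chromane-3,2'-[1,3]dithiane]
Product: 12 rac-5,7-bis(benzyloxy)-2-[4-(benzyloxy)phenyl]chroman-3-one
Conditions: MeI, CaCO3, MeCN/H2O (9:1), 45 °C
Reagents that add atoms: water O
Why: S-Alkylative dithioketal hydrolysis, chosen because MeI is neither an oxidant nor an electrophile toward the electron-rich ring A; epimerisation at C2 is harmless since 12 is racemic.

**Step 7**
Reactants: 12 rac-5,7-bis(benzyloxy)-2-[4-(benzyloxy)phenyl]chroman-3-one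
Product: 13 (2R,3R)-5,7-bis(benzyloxy)-2-[4-(benzyloxy)phenyl]chroman-3-ol (5,7,4'-tri-O-benzyl-(−)-epiafzelechin)
Conditions: RuCl(p-cymene)(TsDPEN) (2 mol %, the enantiomer that delivers the drawn configuration), HCO2H/Et3N (5:2), DMF, 35 °C
Reagents that add atoms: none
Why: Noyori–Ikariya transfer hydrogenation under dynamic kinetic resolution: the C2–H of the alpha-aryl-alpha-aryloxy ketone should exchange fast in HCO2H/Et3N, the chiral catalyst reduces one enantiomer faster and so sets C3 and C2 together, and hydride enters anti to the equatorial C2 aryl group so that the 2-aryl and 3-OH groups emerge cis.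

**Step 8**
Reactants: 13 (2R,3R)-5,7-bis(benzyloxy)-2-[4-(benzyloxy)phenyl]chroman-3-ol
Product: 14 (2R,3R,4S)-5,7-bis(benzyloxy)-2-[4-(benzyloxy)phenyl]-4-(2-ethoxyethoxy)chroman-3-ol (4β ether)
Conditions: DDQ, 2-ethoxyethanol, CH2Cl2, rt
Reagents that add atoms: 2-ethoxyethanol CCOCCO
Why: DDQ hydride abstraction at C4 gives the cation stabilised by ring A (the standard C4 activation of benzylated flavan-3-ols), which the alcohol traps anti to the axial 3-OH; the C4 configuration is not critical because this centre is ionised again in step 12.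

**Step 9**
Reactants: 15 (−)-epicatechin
Product: 16 5,7,3',4'-tetra-O-benzyl-(−)-epicatechin
Conditions: BnBr, K2CO3, DMF, 0 °C to rt
Reagents that add atoms: benzyl bromide BrCc1ccccc1
Why: Williamson etherification of the four phenols, which are far more acidic than the secondary 3-OH, under mild carbonate conditions that should leave C2 and C3 untouched.

**Step 10**
Reactants: 16 5,7,3',4'-tetra-O-benzyl-(−)-epicatechin
Product: 17 8-bromo-5,7,3',4'-tetra-O-benzyl-(−)-epicatechin
Conditions: NBS, CH2Cl2, −78 °C to rt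
Reagents that add atoms: N-bromosuccinimide O=C1CCC(=O)N1Br
Why: Electrophilic bromination of the phloroglucinol-type ring at C8, the more reactive of its two free positions in 5,7-di-O-benzyl flavan-3-ols; the bromine blocks C8 so that the later coupling must occur at C6.

**Step 11**
Reactants: 17 8-bromo-5,7,3',4'-tetra-O-benzyl-(−)-epicatechin; 18 3,4,5-tris(benzyloxy)benzoic acid
Product: 19 8-bromo-5,7,3',4'-tetra-O-benzyl-(−)-epicatechin 3-O-[3,4,5-tris(benzyloxy)benzoate]
Conditions: DCC, DMAP, CH2Cl2, rt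
Reagents that add atoms: none
Why: Steglich esterification of the 3-OH with retention at C3; the gallate is installed before the coupling so that no choice between two secondary hydroxyl groups arises later.

**Step 12**
Reactants: 14 (2R,3R,4S)-5,7-bis(benzyloxy)-2-[4-(benzyloxy)phenyl]-4-(2-ethoxyethoxy)chroman-3-ol; 19 8-bromo-5,7,3',4'-tetra-O-benzyl-(−)-epicatechin 3-O-[3,4,5-tris(benzyloxy)benzoate]
Product: 20 5,7,4'-tri-O-benzyl-(−)-epiafzelechin-(4β→6)-8-bromo-5,7,3',4'-tetra-O-benzyl-(−)-epicatechin 3-O-[3,4,5-tris(benzyloxy)benzoate]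
Conditions: TMSOTf (cat.), 19 (3 equiv, excess recovered), CH2Cl2, −78 °C
Reagents that add atoms: none
Why: Friedel–Crafts-type interflavan coupling: Lewis-acid ionisation of the 4-alkoxy group gives the C4 benzylic cation, which C6 of 19 (the only free position of its phloroglucinol ring) attacks anti to the axial 3-OH, so the new C4 centre should be 4β (3,4-trans, 4R); the excess of 19 suppresses self-condensation of 14.

**Step 13**
Reactants: 20 protected bromo dimer
Product: 21 (−)-epiafzelechin-(4β→6)-(−)-epicatechin 3-O-gallate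
Conditions: H2 (1 atm), Pd(OH)2/C, Et3N, THF/MeOH/H2O, rt
Reagents that add atoms: none
Why: Hydrogenolysis over Pd(OH)2/C cleaves the ten benzyl ethers and, with Et3N as acid scavenger, the aryl C8–Br bond, without touching the gallate ester or the acid-labile interflavan bond.

**Compound list**
1 | 2,4,6-trifluorobenzaldehyde | O=Cc1c(F)cc(F)cc1F | starting material
2 | 2,4-bis(benzyloxy)-6-fluorobenzaldehyde | O=Cc1c(F)cc(OCc2ccccc2)cc1OCc1ccccc1 | intermediate
3 | [2,4-bis(benzyloxy)-6-fluorophenyl]methanol | OCc1c(F)cc(OCc2ccccc2)cc1OCc1ccccc1 | intermediate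
4 | 1,5-bis(benzyloxy)-2-(chloromethyl)-3-fluorobenzene | ClCc1c(F)cc(OCc2ccccc2)cc1OCc1ccccc1 | intermediate
5 | 1,3-dithiane | C1CSCSC1 | starting material
6 | 4-(benzyloxy)benzaldehyde | O=Cc1ccc(OCc2ccccc2)cc1 | starting material
7 | 2-lithio-1,3-dithiane | [Li+].[CH-]1SCCCS1 | intermediate (not isolated)
8 | rac-[4-(benzyloxy)phenyl](1,3-dithian-2-yl)methanol | OC(c1ccc(OCc2ccccc2)cc1)C1SCCCS1 | intermediate
9 | dilithio O,C-dianion of 8 | [Li+].[Li+].[O-]C(c1ccc(OCc2ccccc2)cc1)[C-]1SCCCS1 | intermediate (not isolated)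
10 | lithium rac-[4-(benzyloxy)phenyl]{2-[2,4-bis(benzyloxy)-6-fluorobenzyl]-1,3-dithian-2-yl}methanolate | [Li+].[O-]C(c1ccc(OCc2ccccc2)cc1)C1(Cc2c(F)cc(OCc3ccccc3)cc2OCc2ccccc2)SCCCS1 | intermediate (not isolated)
11 | rac-5,7-bis(benzyloxy)-2-[4-(benzyloxy)phenyl]spiro[chromane-3,2'-[1,3]dithiane] | C1CSC2(Cc3c(OCc4ccccc4)cc(OCc4ccccc4)cc3OC2c2ccc(OCc3ccccc3)cc2)SC1 | intermediate
12 | rac-5,7-bis(benzyloxy)-2-[4-(benzyloxy)phenyl]chroman-3-one | O=C1Cc2c(OCc3ccccc3)cc(OCc3ccccc3)cc2OC1c1ccc(OCc2ccccc2)cc1 | intermediate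
13 | (2R,3R)-5,7-bis(benzyloxy)-2-[4-(benzyloxy)phenyl]chroman-3-ol (2-aryl and 3-OH cis) | O[C@@H]1Cc2c(OCc3ccccc3)cc(OCc3ccccc3)cc2O[C@@H]1c1ccc(OCc2ccccc2)cc1 | intermediate
14 | (2R,3R,4S)-5,7-bis(benzyloxy)-2-[4-(benzyloxy)phenyl]-4-(2-ethoxyethoxy)chroman-3-ol (2,3-cis, 3,4-trans) | CCOCCO[C@H]1c2c(OCc3ccccc3)cc(OCc3ccccc3)cc2O[C@H](c2ccc(OCc3ccccc3)cc2)[C@@H]1O | intermediate
15 | (−)-epicatechin, (2R,3R)-2-(3,4-dihydroxyphenyl)chroman-3,5,7-triol | O[C@@H]1Cc2c(O)cc(O)cc2O[C@@H]1c1ccc(O)c(O)c1 | starting material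
16 | 5,7,3',4'-tetra-O-benzyl-(−)-epicatechin (2R,3R) | O[C@@H]1Cc2c(OCc3ccccc3)cc(OCc3ccccc3)cc2O[C@@H]1c1ccc(OCc2ccccc2)c(OCc2ccccc2)c1 | intermediate
17 | 8-bromo-5,7,3',4'-tetra-O-benzyl-(−)-epicatechin (2R,3R) | O[C@@H]1Cc2c(OCc3ccccc3)cc(OCc3ccccc3)c(Br)c2O[C@@H]1c1ccc(OCc2ccccc2)c(OCc2ccccc2)c1 | intermediate
18 | 3,4,5-tris(benzyloxy)benzoic acid | OC(=O)c1cc(OCc2ccccc2)c(OCc2ccccc2)c(OCc2ccccc2)c1 | starting material
19 | 8-bromo-5,7,3',4'-tetra-O-benzyl-(−)-epicatechin 3-O-[3,4,5-tris(benzyloxy)benzoate] (2R,3R) | O=C(O[C@@H]1Cc2c(OCc3ccccc3)cc(OCc3ccccc3)c(Br)c2O[C@@H]1c1ccc(OCc2ccccc2)c(OCc2ccccc2)c1)c1cc(OCc2ccccc2)c(OCc2ccccc2)c(OCc2ccccc2)c1 | intermediate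
20 | deca-O-benzyl 8-bromo dimer; upper unit (2R,3R,4R) with 4β→6 link, lower unit (2R,3R) | O=C(O[C@@H]1Cc2c(c(Br)c(OCc3ccccc3)c([C@H]3c4c(OCc5ccccc5)cc(OCc5ccccc5)cc4O[C@H](c4ccc(OCc5ccccc5)cc4)[C@@H]3O)c2OCc2ccccc2)O[C@@H]1c1ccc(OCc2ccccc2)c(OCc2ccccc2)c1)c1cc(OCc2ccccc2)c(OCc2ccccc2)c(OCc2ccccc2)c1 | intermediate
21 | (−)-epiafzelechin-(4β→6)-(−)-epicatechin 3-O-gallate; upper unit (2R,3R,4S), lower unit (2R,3R) | O=C(O[C@@H]1Cc2c(cc(O)c([C@H]3c4c(O)cc(O)cc4O[C@H](c4ccc(O)cc4)[C@@H]3O)c2O)O[C@@H]1c1ccc(O)c(O)c1)c1cc(O)c(O)c(O)c1 | target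

**Count**
Total steps: 13. Longest linear sequence: 9 steps (1, 2, 3, 5, 6, 7, 8, 12, 13).

**Steps most likely to fail**

Step 5 (proposed new method). The second deprotonation may be incomplete, the dianion may lose lithium oxide to a ketene dithioacetal, the potassium alkoxide may undergo retro-addition at 65 °C, or fluoride displacement on the electron-rich ring may be too slow. Fallback, from 4, 5 and 6 back to 11, with the two dithiane substitutions in the classical order and the ring closure as a separate step: 2-lithio-1,3-dithiane 7 (from 5) is alkylated with 4 to give 2-[2,4-bis(benzyloxy)-6-fluorobenzyl]-1,3-dithiane F1. F1 is lithiated (n-BuLi, THF, −20 °C) and added to 6 to give rac-[4-(benzyloxy)phenyl]{2-[2,4-bis(benzyloxy)-6-fluorobenzyl]-1,3-dithian-2-yl}methanol F2. F2 is isolated and cyclised by intramolecular SNAr (KH, DMF, 80 °C) to 11.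

Step 7. Discrimination between the two enantiomers of the ketone, or between its faces, may be insufficient, or racemisation at C2 may be slower than reduction. Fallback, from 12 back to 13, by resolution instead of catalysis: reduction with LiBH(s-Bu)3 (THF, −78 °C) should give the racemic 2,3-cis alcohol rac-5,7-bis(benzyloxy)-2-[4-(benzyloxy)phenyl]chroman-3-ol F3. Steglich esterification with (S)-methoxy(phenyl)acetic acid gives the (2R,3R) ester F4 and the (2S,3S) ester F5, which are separated by chromatography or crystallisation. Methanolysis of F4 (K2CO3, MeOH) returns 13.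

Step 12. The cation from 14 may self-condense on its own ring A, and attack by the hindered, bromine-deactivated C6 of 19 may be slow. Fallback, from 14 back to 20, with a thioether leaving group and thiophilic activation: 14 is treated with 2-mercaptobenzothiazole and BF3·OEt2 (CH2Cl2, 0 °C) to give (2R,3S,4S)-4-(1,3-benzothiazol-2-ylsulfanyl)-5,7-bis(benzyloxy)-2-[4-(benzyloxy)phenyl]chroman-3-ol F6. F6 is activated with AgBF4 (THF, 0 °C) in the presence of 19 to give 20.

**Further compounds**
F1 | step 5 | 2-[2,4-bis(benzyloxy)-6-fluorobenzyl]-1,3-dithiane | Fc1cc(OCc2ccccc2)cc(OCc2ccccc2)c1CC1SCCCS1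
F2 | step 5 | rac-[4-(benzyloxy)phenyl]{2-[2,4-bis(benzyloxy)-6-fluorobenzyl]-1,3-dithian-2-yl}methanol | OC(c1ccc(OCc2ccccc2)cc1)C1(Cc2c(F)cc(OCc3ccccc3)cc2OCc2ccccc2)SCCCS1
F3 | step 7 | rac-cis-5,7-bis(benzyloxy)-2-[4-(benzyloxy)phenyl]chroman-3-ol (both enantiomers) | O[C@@H]1Cc2c(OCc3ccccc3)cc(OCc3ccccc3)cc2O[C@@H]1c1ccc(OCc2ccccc2)cc1.O[C@H]1Cc2c(OCc3ccccc3)cc(OCc3ccccc3)cc2O[C@H]1c1ccc(OCc2ccccc2)cc1
F4 | step 7 | (2R,3R)-5,7-bis(benzyloxy)-2-[4-(benzyloxy)phenyl]chroman-3-yl (S)-methoxy(phenyl)acetate | CO[C@H](C(=O)O[C@@H]1Cc2c(OCc3ccccc3)cc(OCc3ccccc3)cc2O[C@@H]1c1ccc(OCc2ccccc2)cc1)c1ccccc1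
F5 | step 7 | (2S,3S)-5,7-bis(benzyloxy)-2-[4-(benzyloxy)phenyl]chroman-3-yl (S)-methoxy(phenyl)acetate | CO[C@H](C(=O)O[C@H]1Cc2c(OCc3ccccc3)cc(OCc3ccccc3)cc2O[C@H]1c1ccc(OCc2ccccc2)cc1)c1ccccc1
F6 | step 12 | (2R,3S,4S)-4-(1,3-benzothiazol-2-ylsulfanyl)-5,7-bis(benzyloxy)-2-[4-(benzyloxy)phenyl]chroman-3-ol | c1ccc2sc(S[C@H]3c4c(OCc5ccccc5)cc(OCc5ccccc5)cc4O[C@H](c4ccc(OCc5ccccc5)cc4)[C@@H]3O)nc2c1
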